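## Retrosynthetic overview

1. Feature used: in the ring C1(=O)–C2(acyl)=C3(OH)–C4H2–C5H2–C6H(OH), C2 is a triacylmethine carbon (bonded to C1, C3 and the side-chain carbonyl C1′), and C1–C6–C5–C4–C3 is the intact carbon chain of (R)-2-hydroxyglutaric acid with C6 as its carbinol carbon.
2. Key disconnection: both ring bonds C2–C1 and C2–C3 are cut. The only ring is closed last by a [5+1] double Claisen annulation, in which the methyl carbon of (8E,10E)-nonadeca-8,10-dien-2-one (11) is acylated twice by methyl (R)-5-oxotetrahydrofuran-2-carboxylate (13).
3. The γ-lactone of 13 is a ring that is not in the target: it masks C6–OH, activates C3, and is cleaved as the carbocycle forms (O→C acyl transfer), so no protecting group is needed.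
4. C6 (R) comes from the chiral pool (lactone acid 12, the deamination product of D-glutamic acid). The (7′E,9′E)-diene of 11 is set by a Suzuki–Miyaura coupling at C8′–C9′ of two hydrometalated terminal alkynes, and the methyl ketone end is added by an acetoacetic ester synthesis.
5. Ring order: one ring only (the cyclohexane-1,3-dione), formed in the final step.

Key step: step 7

Remark: the target is drawn as one enol tautomer of (R)-4-hydroxy-2-acylcyclohexane-1,3-dione, whose β-triketone tautomers equilibrate, so no tautomer control is attempted; (R)-5-oxotetrahydrofuran-2-carboxylic acid is assumed to be a commercial starting material.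

## Route

Step 1
Reactants: 1 6-chlorohex-1-yne
Product: 3 (E)-6-chloro-1-iodohex-1-ene, via alkenylzirconocene chloride 2 (not isolated)
Conditions: Cp2Zr(H)Cl (1.2 equiv), THF, rt; then I2 (1.2 equiv), THF, 0 °C
Reagents that add atoms: iodine, II
Why: Hydrozirconation of the terminal alkyne is a syn addition that places zirconium on the terminal carbon, and iodinolysis of the C–Zr bond proceeds with retention, so the (E)-iodoalkene should result while the primary chloride stays untouched (hydrozirconation–iodination).

Step 2
Reactants: 4 dec-1-yne
Product: 5 (E)-2-(dec-1-en-1-yl)-4,4,5,5-tetramethyl-1,3,2-dioxaborolane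
Conditions: HBpin (1.1 equiv), Cp2Zr(H)Cl (5 mol %), Et3N (10 mol %), neat, 60 °C
Reagents that add atoms: pinacolborane, [H]B1OC(C)(C)C(C)(C)O1
Why: Zirconium-catalysed hydroboration of a terminal alkyne with pinacolborane is a syn, anti-Markovnikov addition and should give the (E)-alkenylboronate only.

Step 3
Reactants: 3 (E)-6-chloro-1-iodohex-1-ene; 5 (E)-2-(dec-1-en-1-yl)-4,4,5,5-tetramethyl-1,3,2-dioxaborolane
Product: 6 (5E,7E)-1-chlorohexadeca-5,7-diene
Conditions: Pd(PPh3)4 (3 mol %), K3PO4 (3 equiv), THF/H2O (5:1), 55 °C
Reagents that add atoms: none
Why: Suzuki–Miyaura cross-coupling of an alkenyl iodide with an alkenylboronate retains the geometry of both partners, which fixes the (E,E)-diene (C7′=C8′ and C9′=C10′ of the target), and Pd(0)/PPh3 should not insert into the unactivated primary C–Cl bond.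

Step 4
Reactants: 6 (5E,7E)-1-chlorohexadeca-5,7-diene; 7 ethyl acetoacetate
Product: 9 ethyl (7E,9E)-2-acetyloctadeca-7,9-dienoate, via dienyl iodide 8 (not isolated)
Conditions: 7 (3 equiv), K2CO3 (2 equiv), KI (0.2 equiv), DMF, 70 °C
Reagents that add atoms: none
Why: In this acetoacetic ester alkylation the potassium enolate of 7 is C-alkylated in an SN2 reaction by iodide 8, formed in situ from 6 by halide exchange, the excess of 7 suppresses dialkylation, and the new stereocentre at C2 is racemic and is removed in step 5.

Step 5
Reactants: 9 ethyl (7E,9E)-2-acetyloctadeca-7,9-dienoate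
Product: 11 (8E,10E)-nonadeca-8,10-dien-2-one, via β-keto acid 10 (not isolated)
Conditions: 2 M NaOH, EtOH, 40 °C; then 2 M HCl to pH 2, 60 °C
Reagents that add atoms: none
Why: Ketonic hydrolysis of the acetoacetic ester, that is saponification with dilute base followed by decarboxylation of β-keto acid 10 through its cyclic six-membered transition state on acidification and gentle warming, should give the methyl ketone with the remote diene unchanged.

Step 6
Reactants: 12 (R)-5-oxotetrahydrofuran-2-carboxylic acid
Product: 13 methyl (R)-5-oxotetrahydrofuran-2-carboxylate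
Conditions: MeI (1.5 equiv), KHCO3 (1.5 equiv), DMF, rt
Reagents that add atoms: iodomethane, CI
Why: SN2 O-methylation of the carboxylate under weakly basic, non-nucleophilic conditions should give the ester without opening the γ-lactone or touching the C2 stereocentre.

Step 7
Reactants: 11 (8E,10E)-nonadeca-8,10-dien-2-one; 13 methyl (R)-5-oxotetrahydrofuran-2-carboxylate
Product: 17 (6R)-3,6-dihydroxy-2-[(7E,9E)-octadeca-7,9-dienoyl]cyclohex-2-en-1-one, via lithium enolate 14 (not isolated), via lactone diketone 15 (not isolated), via hydroxy diketo ester 16 (not isolated)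
Conditions: 11 (2.05 equiv), LDA (2.0 equiv), THF, −78 °C; then added to 13 (1.0 equiv), THF, −78 → 0 °C; then NaOMe (1.5 equiv), MeOH, 0 → 40 °C; then cold 1 M HCl to pH 3
Reagents that add atoms: none
Why: Kinetic deprotonation of 11 at its methyl group gives 14, which undergoes a crossed Claisen condensation at the α-oxygenated methyl ester of 13 (the more electrophilic of its two carbonyl groups) to give 15, whose acidic proton is taken by the second equivalent of 14 (returned as recoverable 11); methoxide then opens the lactone to 16, and the diketonate carbon attacks the new methyl ester in a Dieckmann-type closure that ends in the stable triketonate of 17. The closest known reaction types are the acylation of methyl ketone enolates by esters to β-diketones and the alkoxide-mediated cyclisation of 5,7-dioxo esters to 2-acylcyclohexane-1,3-diones. The six-membered carbocycle closes by a 6-exo-trig C-acylation (C2 onto C3 of 17) that is made irreversible by deprotonation of the strongly acidic β-triketone. No stereocentre is formed: C6 is carried over from 12, and it should not epimerise because no amide base ever meets 13 and because the carbonyl group next to C6 in 15, 16 and 17 is part of a delocalised di- or triketonate that resists a second enolisation. The step needs methyl-over-methylene selectivity in the enolisation of 11 (secured by LDA at −78 °C) and C- over O-acylation in the closure (O-acylation is reversible under methoxide, C-acylation is not), whereas the order in which the two carbonyl groups of 13 are attacked does not matter, since C2 ends up bonded to both.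

## Compound list

1 | 6-chlorohex-1-yne | C#CCCCCCl | starting material
2 | (E)-(6-chlorohex-1-en-1-yl)zirconocene chloride (Cp drawn σ-bonded) | ClCCCC/C=C/[Zr](Cl)(C1C=CC=C1)C1C=CC=C1 | intermediate
3 | (E)-6-chloro-1-iodohex-1-ene | ClCCCC/C=C/I | intermediate
4 | dec-1-yne | CCCCCCCCC#C | starting material
5 | (E)-2-(dec-1-en-1-yl)-4,4,5,5-tetramethyl-1,3,2-dioxaborolane | CCCCCCCC/C=C/B1OC(C)(C)C(C)(C)O1 | intermediate
6 | (5E,7E)-1-chlorohexadeca-5,7-diene | ClCCCC/C=C/C=C/CCCCCCCC | intermediate
7 | ethyl acetoacetate (ethyl 3-oxobutanoate) | CC(=O)CC(=O)OCC | starting material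
8 | (5E,7E)-1-iodohexadeca-5,7-diene | ICCCC/C=C/C=C/CCCCCCCC | intermediate
9 | ethyl (7E,9E)-2-acetyloctadeca-7,9-dienoate (racemic at C2) | CCCCCCCC/C=C/C=C/CCCCC(C(C)=O)C(=O)OCC | intermediate
10 | (7E,9E)-2-acetyloctadeca-7,9-dienoic acid (racemic at C2) | CCCCCCCC/C=C/C=C/CCCCC(C(C)=O)C(=O)O | intermediate
11 | (8E,10E)-nonadeca-8,10-dien-2-one | CCCCCCCC/C=C/C=C/CCCCCC(C)=O | intermediate
12 | (R)-5-oxotetrahydrofuran-2-carboxylic acid | OC(=O)[C@H]1CCC(=O)O1 | starting material
13 | methyl (R)-5-oxotetrahydrofuran-2-carboxylate | COC(=O)[C@H]1CCC(=O)O1 | intermediate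
14 | lithium (8E,10E)-nonadeca-1,8,10-trien-2-olate | [Li]OC(=C)CCCCC/C=C/C=C/CCCCCCCC | intermediate
15 | (5R)-5-[(9E,11E)-3-oxoicosa-9,11-dienoyl]oxolan-2-one (formed as its diketonate) | CCCCCCCC/C=C/C=C/CCCCCC(=O)CC(=O)[C@H]1CCC(=O)O1 | intermediate
16 | methyl (4R,13E,15E)-4-hydroxy-5,7-dioxotetracosa-13,15-dienoate (formed as its diketonate) | CCCCCCCC/C=C/C=C/CCCCCC(=O)CC(=O)[C@H](O)CCC(=O)OC | intermediate
17 | (6R)-3,6-dihydroxy-2-[(7E,9E)-octadeca-7,9-dienoyl]cyclohex-2-en-1-one (CNP0169831.1) | CCCCCCCC/C=C/C=C/CCCCCC(=O)C1=C(O)CC[C@@H](O)C1=O | target

## Step count and risks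

Total step count: 7. Longest linear sequence: 5 (steps 1, 3, 4, 5 and 7, from 6-chlorohex-1-yne).

**Step 7 (key step).** The intermolecular first acylation may stall through proton transfer between the enolate and the growing β-diketone. It may also be diverted into attack of a second enolate on the remaining carbonyl group, or be accompanied by base-induced epimerisation at the α-oxygenated centre of 13. In the methoxide stage, the α′-hydroxy-β-diketone may cyclodehydrate instead of closing the carbocycle. The fallback separates the two C–C bond formations and removes all base from the first one. It sets out from 11 and 12. Ketone 11 would be converted through enolate 14 (LDA, THF, −78 °C; then Me3SiCl) into trimethyl{[(8E,10E)-nonadeca-1,8,10-trien-2-yl]oxy}silane F1. Acid 12 would be converted with oxalyl chloride and catalytic DMF in CH2Cl2 into (R)-5-oxotetrahydrofuran-2-carbonyl chloride F2. A ZnCl2-mediated C-acylation of the silyl enol ether F1 by F2 in CH2Cl2 (Mukaiyama-type acylation) should give the lactone diketone as an isolated compound with its hydroxyl group still masked. The fallback comes back to the route at 15, which is then closed to 17 with NaOMe in MeOH as a separate operation.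

**Step 4.** Halide exchange and substitution at the unactivated primary chloride may be slow, and the ambident acetoacetate anion may undergo O-alkylation and dialkylation. The fallback replaces the stabilised enolate by a metalated hydrazone and makes the decarboxylation unnecessary. It sets out from 6, which would be converted with NaI in refluxing acetone into the isolated iodide 8. Commercial acetone N,N-dimethylhydrazone would be deprotonated with LDA in THF at 0 °C to the lithiated acetone N,N-dimethylhydrazone F3. Alkylation of F3 with 8 at −78 → 0 °C should give (8E,10E)-nonadeca-8,10-dien-2-one N,N-dimethylhydrazone F4. Two-phase hydrolysis of F4 with aqueous oxalic acid comes back to the route at 11 and replaces steps 4 and 5.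

**Step 3.** Transmetalation of the pinacol boronate may be slow, which would allow protodeboronation, homocoupling and partial loss of alkene geometry during prolonged heating with base. The fallback uses a base-free coupling of an organozinc made directly from the alkyne. It sets out from 4, which would be hydrozirconated (Cp2Zr(H)Cl, THF, rt) to (E)-dec-1-en-1-ylzirconocene chloride F5. Transmetalation of F5 with ZnCl2 would give (E)-dec-1-en-1-ylzinc chloride F6. Negishi coupling of F6 with iodide 3 (Pd(PPh3)4, THF, rt) comes back to the route at 6 and replaces steps 2 and 3.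

Further compounds
F1 | step 7 | trimethyl{[(8E,10E)-nonadeca-1,8,10-trien-2-yl]oxy}silane | C=C(CCCCC/C=C/C=C/CCCCCCCC)O[Si](C)(C)C
F2 | step 7 | (R)-5-oxotetrahydrofuran-2-carbonyl chloride | ClC(=O)[C@H]1CCC(=O)O1
F3 | step 4 | lithiated acetone N,N-dimethylhydrazone | [Li]CC(C)=NN(C)C
F4 | step 4 | (8E,10E)-nonadeca-8,10-dien-2-one N,N-dimethylhydrazone | CCCCCCCC/C=C/C=C/CCCCCC(C)=NN(C)C
F5 | step 3 | (E)-dec-1-en-1-ylzirconocene chloride | CCCCCCCC/C=C/[Zr](Cl)(C1C=CC=C1)C1C=CC=C1
F6 | step 3 | (E)-dec-1-en-1-ylzinc chloride | CCCCCCCC/C=C/[Zn]Cl
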